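**Plan**

- Cuts: (i) the stilbene C=C (Horner–Wadsworth–Emmons reaction of a C7 aldehyde); (ii) the aryl ether bond O4–C4a of the 1,4-dioxane ring, traced back by an O→O aryl shift (Smiles) to a 2-aryl-1,5-benzodioxepin-3-ol in which the later CH2OH carbon is still a ring atom; (iii) C2–O1 (carbenoid O–H insertion), CH2–O (phenoxide alkylation) and ArCH2–C (Grignard/epichlorohydrin).
- Forward: chloroketone 6 O-alkylates the 4-OH of 3,4,5-trihydroxybenzonitrile; diazo transfer and Rh O–H insertion close the seven-membered dioxepinone; transfer hydrogenation gives the cis-alcohol; base contracts the ring 7→6; then DIBAL-H, HWE olefination and deprotection.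
- Enabling feature: C7 of the benzodioxane, which carries the styryl group, is para to C4a (the carbon bearing O4) and meta to C8a. Held as a nitrile it makes C4a the only SNAr-active carbon, so the C3 alkoxide adds ipso at C4a and the CH2–O unit leaves the ring as the hydroxymethyl group. The same acceptor makes the 4-OH of the triol the most acidic, which puts O4 next to the 5-OH.
- Stereochemistry: C2 and C3 are set together as the cis-(2S,3S) dioxepinol by Ru–TsDPEN transfer hydrogenation with dynamic kinetic resolution of the racemic α-aryl ketone. No bond to C2 or C3 is broken in the contraction, which turns the cis-dioxepinol into the trans-(2S,3S) benzodioxane. The alkene is E from the HWE step.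

Key step: step 9

Assumption: in step 8 the aryl-bearing α-carbon of ketone 11 is taken to play the part of the aryl group in the usual Ru–TsDPEN model, so the (S,S) catalyst is written; if the sense proves opposite, the (R,R) catalyst is used.

**Route**

Step 1
Reactants: 1 4-bromo-2,6-dimethoxyphenol
Product: 2 5-bromo-1,3-dimethoxy-2-(methoxymethoxy)benzene
Conditions: NaH, MOMCl, THF–DMF, 0 °C → rt
Reagents that add atoms: chloromethyl methyl ether (MOMCl), COCCl
Why: Williamson-type O-alkylation of the phenoxide gives the MOM ether, which should survive Grignard formation, base and hydride and is removed by acid at the end.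

Step 2
Reactants: 2 5-bromo-1,3-dimethoxy-2-(methoxymethoxy)benzene; 3 (±)-epichlorohydrin
Product: 5 1-chloro-3-[3,5-dimethoxy-4-(methoxymethoxy)phenyl]propan-2-ol (racemic), via aryl Grignard reagent 4 (not isolated)
Conditions: Mg, THF, reflux; then CuI (10 mol%), 3, −40 → 0 °C; aq NH4Cl
Reagents that add atoms: none
Why: Copper-catalysed opening of the epoxide by the aryl Grignard reagent at the terminal CH2 should give the chlorohydrin; its stereocentre is removed in step 3.

Step 3
Reactants: 5 1-chloro-3-[3,5-dimethoxy-4-(methoxymethoxy)phenyl]propan-2-ol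
Product: 6 1-chloro-3-[3,5-dimethoxy-4-(methoxymethoxy)phenyl]propan-2-one
Conditions: Dess–Martin periodinane, CH2Cl2, 0 °C → rt
Reagents that add atoms: none
Why: Dess–Martin oxidation of the secondary alcohol should give the α-chloroketone without touching the MOM ether or the electron-rich ring.

Step 4
Reactants: 6 1-chloro-3-[3,5-dimethoxy-4-(methoxymethoxy)phenyl]propan-2-one; 7 3,4,5-trihydroxybenzonitrile
Product: 8 4-{3-[3,5-dimethoxy-4-(methoxymethoxy)phenyl]-2-oxopropoxy}-3,5-dihydroxybenzonitrile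
Conditions: KHCO3 (1.05 equiv), KI (cat.), DMF, rt
Reagents that add atoms: none
Why: Williamson ether synthesis; with one equivalent of weak base only the 4-OH, para to the nitrile and the most acidic, is deprotonated and should displace the activated α-chloride.

Step 5
Reactants: 8 4-{3-[3,5-dimethoxy-4-(methoxymethoxy)phenyl]-2-oxopropoxy}-3,5-dihydroxybenzonitrile
Product: 9 4-{3-diazo-3-[3,5-dimethoxy-4-(methoxymethoxy)phenyl]-2-oxopropoxy}-3,5-dihydroxybenzonitrile
Conditions: p-ABSA, DBU, MeCN, 0 °C → rt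
Reagents that add atoms: 4-acetamidobenzenesulfonyl azide (p-ABSA), CC(=O)Nc1ccc(cc1)S(=O)(=O)N=[N+]=[N-]
Why: Regitz diazo transfer should occur at the benzylic CH2, which is activated by both the aryl group and the ketone and gives the conjugated aryl diazoketone.

Step 6
Reactants: 9 4-{3-diazo-3-[3,5-dimethoxy-4-(methoxymethoxy)phenyl]-2-oxopropoxy}-3,5-dihydroxybenzonitrile
Product: 10 2-[3,5-dimethoxy-4-(methoxymethoxy)phenyl]-6-hydroxy-3-oxo-3,4-dihydro-2H-1,5-benzodioxepine-8-carbonitrile (racemic)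
Conditions: Rh2(OAc)4 (1 mol%), CH2Cl2, 40 °C, slow addition (final about 2 mM)
Reagents that add atoms: none
Why: Intramolecular Rh-carbenoid O–H insertion into one of the two equivalent flanking phenols should close the seven-membered ring and form C2–O1; the C2 centre is racemic and stays epimerisable.

Step 7
Reactants: 10 2-[3,5-dimethoxy-4-(methoxymethoxy)phenyl]-6-hydroxy-3-oxo-3,4-dihydro-2H-1,5-benzodioxepine-8-carbonitrile
Product: 11 2-[3,5-dimethoxy-4-(methoxymethoxy)phenyl]-6-(methoxymethoxy)-3-oxo-3,4-dihydro-2H-1,5-benzodioxepine-8-carbonitrile (racemic)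
Conditions: MOMCl, iPr2NEt, CH2Cl2, 0 °C → rt
Reagents that add atoms: chloromethyl methyl ether (MOMCl), COCCl
Why: O-alkylation of the remaining phenol is needed because a phenoxide ortho to C5a would switch off the later SNAr step.

Step 8
Reactants: 11 2-[3,5-dimethoxy-4-(methoxymethoxy)phenyl]-6-(methoxymethoxy)-3-oxo-3,4-dihydro-2H-1,5-benzodioxepine-8-carbonitrile
Product: 12 (2S,3S)-2-[3,5-dimethoxy-4-(methoxymethoxy)phenyl]-3-hydroxy-6-(methoxymethoxy)-3,4-dihydro-2H-1,5-benzodioxepine-8-carbonitrile (cis)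
Conditions: RuCl[(S,S)-TsDPEN](p-cymene) (2 mol%), HCO2H–Et3N (5:2), DMF, 40 °C, degassed
Reagents that add atoms: none
Why: Noyori asymmetric transfer hydrogenation with dynamic kinetic resolution: C2 epimerises through the enol under Et3N, and the catalyst should reduce the matched enantiomer with hydride delivery anti to the C2 aryl group, setting C3 (S) and C2 (S) as the cis-alcohol.

Step 9
Reactants: 12 (2S,3S)-2-[3,5-dimethoxy-4-(methoxymethoxy)phenyl]-3-hydroxy-6-(methoxymethoxy)-3,4-dihydro-2H-1,5-benzodioxepine-8-carbonitrile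
Product: 14 (2S,3S)-3-({[tert-butyl(dimethyl)silyl]oxy}methyl)-2-[3,5-dimethoxy-4-(methoxymethoxy)phenyl]-5-(methoxymethoxy)-2,3-dihydro-1,4-benzodioxine-7-carbonitrile (trans), via sodium alkoxide of the contracted alcohol 13 (not isolated)
Conditions: NaH (1.2 equiv), DMF, 0 → 60 °C; then TBSCl, 0 °C → rt
Reagents that add atoms: tert-butyldimethylsilyl chloride (TBSCl), CC(C)(C)[Si](C)(C)Cl
Why: The C3 alkoxide adds to C5a, the aromatic carbon that bears ring oxygen O5 and stands para to the nitrile, to give a cyanocyclohexadienide (Meisenheimer) adduct whose two oxygens at C5a form a 6,8-dioxabicyclo[3.2.1]octane-type ketal; loss of O5 opens the seven-membered ring and leaves the six-membered 1,4-dioxane ring, with C4 and O5 expelled as the CH2O− group, which TBSCl then caps. The closest known reaction type is the base-mediated O→O Smiles rearrangement of 2-(aryloxy)ethanols on acceptor-substituted arenes, here run inside a ring so that it becomes a ring contraction. The new O–C5a bond closes by 5-exo-trig attack on the arene (five-membered O–C3–C4–O5–C5a ring of the adduct), and the dioxane ring is what remains after C5a–O5 cleavage. No stereocentre is formed: the C3–O and C2–O1 bonds stay intact, so the cis-(2S,3S) dioxepinol is carried over to the trans-(2S,3S) benzodioxane. The step needs attack at C5a and not at C9a, and a forward equilibrium: C9a is meta to the nitrile and would require a four-membered adduct, and the six-membered ring with a primary alkoxide (removed by silylation) should be the more stable side.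

Step 10
Reactants: 14 (2S,3S)-3-({[tert-butyl(dimethyl)silyl]oxy}methyl)-2-[3,5-dimethoxy-4-(methoxymethoxy)phenyl]-5-(methoxymethoxy)-2,3-dihydro-1,4-benzodioxine-7-carbonitrile
Product: 15 (2S,3S)-3-({[tert-butyl(dimethyl)silyl]oxy}methyl)-2-[3,5-dimethoxy-4-(methoxymethoxy)phenyl]-5-(methoxymethoxy)-2,3-dihydro-1,4-benzodioxine-7-carbaldehyde
Conditions: DIBAL-H, CH2Cl2, −78 °C; aq Rochelle salt, then silica gel
Reagents that add atoms: water, O
Why: DIBAL-H reduction of the aryl nitrile stops at the aldimine, which hydrolyses to the aldehyde on work-up; MOM and TBS ethers and both stereocentres are not affected.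

Step 11
Reactants: 16 3,5-dihydroxybenzyl alcohol
Product: 17 [3,5-bis(methoxymethoxy)phenyl]methanol
Conditions: MOMCl (2.2 equiv), K2CO3, acetone, 0 °C → rt
Reagents that add atoms: chloromethyl methyl ether (MOMCl), COCCl
Why: Under carbonate only the phenols are deprotonated, so O-alkylation should be selective for the two phenolic positions.

Step 12
Reactants: 17 [3,5-bis(methoxymethoxy)phenyl]methanol
Product: 19 diethyl {[3,5-bis(methoxymethoxy)phenyl]methyl}phosphonate, via benzylic bromide 18 (not isolated)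
Conditions: CBr4, PPh3, CH2Cl2, 0 °C; filtration; then P(OEt)3, 120 °C
Reagents that add atoms: triethyl phosphite, CCOP(OCC)OCC; carbon tetrabromide (bromine of 18 only), BrC(Br)(Br)Br
Why: Appel bromination followed by Michaelis–Arbuzov reaction of the benzylic bromide should give the phosphonate.

Step 13
Reactants: 15 (2S,3S)-3-({[tert-butyl(dimethyl)silyl]oxy}methyl)-2-[3,5-dimethoxy-4-(methoxymethoxy)phenyl]-5-(methoxymethoxy)-2,3-dihydro-1,4-benzodioxine-7-carbaldehyde; 19 diethyl {[3,5-bis(methoxymethoxy)phenyl]methyl}phosphonate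
Product: 20 (2S,3S)-7-{(E)-2-[3,5-bis(methoxymethoxy)phenyl]ethenyl}-3-({[tert-butyl(dimethyl)silyl]oxy}methyl)-2-[3,5-dimethoxy-4-(methoxymethoxy)phenyl]-5-(methoxymethoxy)-2,3-dihydro-1,4-benzodioxine
Conditions: NaH, 15-crown-5 (cat.), THF, 0 °C; then 15, 0 °C → rt
Reagents that add atoms: none
Why: Horner–Wadsworth–Emmons olefination of a non-enolisable aryl aldehyde with a benzylphosphonate anion should give the E-stilbene; the capped CH2O group cannot re-enter an aryl shift now that C7 bears a formyl group.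

Step 14
Reactants: 20 (2S,3S)-7-{(E)-2-[3,5-bis(methoxymethoxy)phenyl]ethenyl}-3-({[tert-butyl(dimethyl)silyl]oxy}methyl)-2-[3,5-dimethoxy-4-(methoxymethoxy)phenyl]-5-(methoxymethoxy)-2,3-dihydro-1,4-benzodioxine
Product: 21 (2S,3S)-7-[(E)-2-(3,5-dihydroxyphenyl)ethenyl]-2-(4-hydroxy-3,5-dimethoxyphenyl)-3-(hydroxymethyl)-2,3-dihydro-1,4-benzodioxin-5-ol (target)
Conditions: 2 M HCl, MeOH–THF, 40 °C, argon, dark
Reagents that add atoms: none
Why: Acid-catalysed acetal exchange should remove the four aryl MOM ethers and the primary TBS ether in one operation without reducing or isomerising the stilbene; the trans-benzodioxane is the thermodynamically preferred isomer.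

**Compound list**

1 | 4-bromo-2,6-dimethoxyphenol | COc1cc(Br)cc(OC)c1O | starting material
2 | 5-bromo-1,3-dimethoxy-2-(methoxymethoxy)benzene | COCOc1c(OC)cc(Br)cc1OC | intermediate
3 | (±)-epichlorohydrin | ClCC1CO1 | starting material
4 | [3,5-dimethoxy-4-(methoxymethoxy)phenyl]magnesium bromide | COCOc1c(OC)cc([Mg]Br)cc1OC | intermediate (not isolated)
5 | 1-chloro-3-[3,5-dimethoxy-4-(methoxymethoxy)phenyl]propan-2-ol (racemic) | COCOc1c(OC)cc(CC(O)CCl)cc1OC | intermediate
6 | 1-chloro-3-[3,5-dimethoxy-4-(methoxymethoxy)phenyl]propan-2-one | COCOc1c(OC)cc(CC(=O)CCl)cc1OC | intermediate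
7 | 3,4,5-trihydroxybenzonitrile | N#Cc1cc(O)c(O)c(O)c1 | starting material
8 | 4-{3-[3,5-dimethoxy-4-(methoxymethoxy)phenyl]-2-oxopropoxy}-3,5-dihydroxybenzonitrile | COCOc1c(OC)cc(CC(=O)COc2c(O)cc(C#N)cc2O)cc1OC | intermediate
9 | 4-{3-diazo-3-[3,5-dimethoxy-4-(methoxymethoxy)phenyl]-2-oxopropoxy}-3,5-dihydroxybenzonitrile | COCOc1c(OC)cc(C(=[N+]=[N-])C(=O)COc2c(O)cc(C#N)cc2O)cc1OC | intermediate
10 | 2-[3,5-dimethoxy-4-(methoxymethoxy)phenyl]-6-hydroxy-3-oxo-3,4-dihydro-2H-1,5-benzodioxepine-8-carbonitrile (racemic) | COCOc1c(OC)cc(C2Oc3cc(C#N)cc(O)c3OCC2=O)cc1OC | intermediate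
11 | 2-[3,5-dimethoxy-4-(methoxymethoxy)phenyl]-6-(methoxymethoxy)-3-oxo-3,4-dihydro-2H-1,5-benzodioxepine-8-carbonitrile (racemic) | COCOc1c(OC)cc(C2Oc3cc(C#N)cc(OCOC)c3OCC2=O)cc1OC | intermediate
12 | (2S,3S)-2-[3,5-dimethoxy-4-(methoxymethoxy)phenyl]-3-hydroxy-6-(methoxymethoxy)-3,4-dihydro-2H-1,5-benzodioxepine-8-carbonitrile | COCOc1c(OC)cc([C@@H]2Oc3cc(C#N)cc(OCOC)c3OC[C@@H]2O)cc1OC | intermediate
13 | sodium {(2S,3S)-7-cyano-2-[3,5-dimethoxy-4-(methoxymethoxy)phenyl]-5-(methoxymethoxy)-2,3-dihydro-1,4-benzodioxin-3-yl}methanolate | COCOc1c(OC)cc([C@@H]2Oc3cc(C#N)cc(OCOC)c3O[C@H]2C[O-])cc1OC.[Na+] | intermediate (not isolated)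
14 | (2S,3S)-3-({[tert-butyl(dimethyl)silyl]oxy}methyl)-2-[3,5-dimethoxy-4-(methoxymethoxy)phenyl]-5-(methoxymethoxy)-2,3-dihydro-1,4-benzodioxine-7-carbonitrile | COCOc1c(OC)cc([C@@H]2Oc3cc(C#N)cc(OCOC)c3O[C@H]2CO[Si](C)(C)C(C)(C)C)cc1OC | intermediate
15 | (2S,3S)-3-({[tert-butyl(dimethyl)silyl]oxy}methyl)-2-[3,5-dimethoxy-4-(methoxymethoxy)phenyl]-5-(methoxymethoxy)-2,3-dihydro-1,4-benzodioxine-7-carbaldehyde | COCOc1c(OC)cc([C@@H]2Oc3cc(C=O)cc(OCOC)c3O[C@H]2CO[Si](C)(C)C(C)(C)C)cc1OC | intermediate
16 | 3,5-dihydroxybenzyl alcohol | OCc1cc(O)cc(O)c1 | starting material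
17 | [3,5-bis(methoxymethoxy)phenyl]methanol | COCOc1cc(CO)cc(OCOC)c1 | intermediate
18 | 1-(bromomethyl)-3,5-bis(methoxymethoxy)benzene | COCOc1cc(CBr)cc(OCOC)c1 | intermediate (not isolated)
19 | diethyl {[3,5-bis(methoxymethoxy)phenyl]methyl}phosphonate | CCOP(=O)(Cc1cc(OCOC)cc(OCOC)c1)OCC | intermediate
20 | (2S,3S)-7-{(E)-2-[3,5-bis(methoxymethoxy)phenyl]ethenyl}-3-({[tert-butyl(dimethyl)silyl]oxy}methyl)-2-[3,5-dimethoxy-4-(methoxymethoxy)phenyl]-5-(methoxymethoxy)-2,3-dihydro-1,4-benzodioxine | COCOc1c(OC)cc([C@@H]2Oc3cc(/C=C/c4cc(OCOC)cc(OCOC)c4)cc(OCOC)c3O[C@H]2CO[Si](C)(C)C(C)(C)C)cc1OC | intermediate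
21 | (2S,3S)-7-[(E)-2-(3,5-dihydroxyphenyl)ethenyl]-2-(4-hydroxy-3,5-dimethoxyphenyl)-3-(hydroxymethyl)-2,3-dihydro-1,4-benzodioxin-5-ol | COc1cc([C@@H]2Oc3cc(/C=C/c4cc(O)cc(O)c4)cc(O)c3O[C@H]2CO)cc(OC)c1O | target

**Step count and risks**

Total steps: 14. Longest linear sequence: 12 (steps 1–10, 13, 14).

Steps most likely to fail:

Step 9. The alkoxide may add too slowly to C5a, which is activated only by the para nitrile and flanked by two oxygen substituents. Displacement of the O1 aryloxide from C2 (epoxide formation and 6-exo re-closure to a constitutional isomer) could then compete, or the equilibrium might not lie far enough on the six-membered side. The fallback changes the acceptor and the order of events. It sets out from 12: DIBAL-H reduction of the nitrile should give (2S,3S)-2-[3,5-dimethoxy-4-(methoxymethoxy)phenyl]-3-hydroxy-6-(methoxymethoxy)-3,4-dihydro-2H-1,5-benzodioxepine-8-carbaldehyde F1. Its formyl group is the stronger para acceptor, so the aryl shift can be run as a carbonate-mediated equilibration (K2CO3, DMF, 60 °C) to (2S,3S)-2-[3,5-dimethoxy-4-(methoxymethoxy)phenyl]-3-(hydroxymethyl)-5-(methoxymethoxy)-2,3-dihydro-1,4-benzodioxine-7-carbaldehyde F2. Silylation (TBSCl, imidazole, DMF) comes back to the route at 15.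

Step 8. The catalyst may discriminate poorly between the two α-oxygenated flanks of this dialkyl-type ketone, or C2 may epimerise too slowly, so that enantio- or diastereoselectivity is lost. The fallback separates reduction from resolution and sets out from 11. L-Selectride (THF, −78 °C), with hydride delivery anti to the aryl group, should give the racemic cis-alcohol, rac-(2S*,3S*)-2-[3,5-dimethoxy-4-(methoxymethoxy)phenyl]-3-hydroxy-6-(methoxymethoxy)-3,4-dihydro-2H-1,5-benzodioxepine-8-carbonitrile F3. Lipase-catalysed acylation (Burkholderia cepacia lipase, vinyl acetate, MTBE) is expected by the Kazlauskas rule to convert the (3R) enantiomer into (2R,3R)-8-cyano-2-[3,5-dimethoxy-4-(methoxymethoxy)phenyl]-6-(methoxymethoxy)-3,4-dihydro-2H-1,5-benzodioxepin-3-yl acetate F4. The unreacted alcohol, separated by chromatography, is 12, where the route is rejoined.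

Step 6. Closure of the seven-membered ring may lose to intermolecular O–H insertion and oligomerisation, and the diazo transfer of step 5 in the presence of two phenoxides is also at risk. The fallback replaces the carbenoid by an SN2 closure and sets out from 8. Acetylation (Ac2O, pyridine) should give 5-cyano-2-{3-[3,5-dimethoxy-4-(methoxymethoxy)phenyl]-2-oxopropoxy}-1,3-phenylene diacetate F5. Bromination of the benzylic ketone enol (PhNMe3Br3, THF, 0 °C) should give 2-{3-bromo-3-[3,5-dimethoxy-4-(methoxymethoxy)phenyl]-2-oxopropoxy}-5-cyano-1,3-phenylene diacetate F6. K2CO3 in MeOH–THF at high dilution should then remove the acetates and close the ring by Williamson displacement of the bromide, coming back to the route at 10.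

Further compounds
F1 | step 9 | (2S,3S)-2-[3,5-dimethoxy-4-(methoxymethoxy)phenyl]-3-hydroxy-6-(methoxymethoxy)-3,4-dihydro-2H-1,5-benzodioxepine-8-carbaldehyde | COCOc1c(OC)cc([C@@H]2Oc3cc(C=O)cc(OCOC)c3OC[C@@H]2O)cc1OC
F2 | step 9 | (2S,3S)-2-[3,5-dimethoxy-4-(methoxymethoxy)phenyl]-3-(hydroxymethyl)-5-(methoxymethoxy)-2,3-dihydro-1,4-benzodioxine-7-carbaldehyde | COCOc1c(OC)cc([C@@H]2Oc3cc(C=O)cc(OCOC)c3O[C@H]2CO)cc1OC
F3 | step 8 | rac-(2S*,3S*)-2-[3,5-dimethoxy-4-(methoxymethoxy)phenyl]-3-hydroxy-6-(methoxymethoxy)-3,4-dihydro-2H-1,5-benzodioxepine-8-carbonitrile (both enantiomers) | COCOc1c(OC)cc([C@@H]2Oc3cc(C#N)cc(OCOC)c3OC[C@@H]2O)cc1OC.COCOc1c(OC)cc([C@H]2Oc3cc(C#N)cc(OCOC)c3OC[C@H]2O)cc1OC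
F4 | step 8 | (2R,3R)-8-cyano-2-[3,5-dimethoxy-4-(methoxymethoxy)phenyl]-6-(methoxymethoxy)-3,4-dihydro-2H-1,5-benzodioxepin-3-yl acetate | COCOc1c(OC)cc([C@H]2Oc3cc(C#N)cc(OCOC)c3OC[C@H]2OC(C)=O)cc1OC
F5 | step 6 | 5-cyano-2-{3-[3,5-dimethoxy-4-(methoxymethoxy)phenyl]-2-oxopropoxy}-1,3-phenylene diacetate | COCOc1c(OC)cc(CC(=O)COc2c(OC(C)=O)cc(C#N)cc2OC(C)=O)cc1OC
F6 | step 6 | 2-{3-bromo-3-[3,5-dimethoxy-4-(methoxymethoxy)phenyl]-2-oxopropoxy}-5-cyano-1,3-phenylene diacetate | COCOc1c(OC)cc(C(Br)C(=O)COc2c(OC(C)=O)cc(C#N)cc2OC(C)=O)cc1OC
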